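**Retrosynthetic overview**

1. Target 25 ⇐ keto-butenolide 20 by reagent-controlled reduction of the C6 ketone, C6 methacrylate, C2 acetate and desilylation.
2. 20 ⇐ cyclohexanol 13 + α-keto ester 17 in one flask: anionic oxy-Cope ring expansion (C8–C9), aldol of the allenolate carbon C7 onto C11, then acid lactonisation of the C12 carboxyl oxygen onto C8.
3. Enabling feature: C6 (oxygen-bearing) and the E C1=C10 alkene are 1,5-related through C7–C8–C9 of the ten-membered ring (oxy-Cope retron), and the butenolide ring-fusion atoms C7/C8 are the α/β carbons of that latent C6 carbonyl, so the fused lactone O–C8(=C9)–C7=C11–C12(=O) is a dehydrated adduct of a C6/C8 vinylogous ester and an α-keto acid.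
4. 13 ⇐ cyclohexanone 11 ⇐ acyclic aldehyde 9 by intramolecular carbonyl-ene closure; 9 ⇐ prenal by Keck allylation (C2), Wacker oxidation and chelation-controlled Mukaiyama aldol (C4).
5. Ring order: six-membered carbocycle (step 7), then ten-membered carbocycle and butenolide together (step 13).

Key step: step 13

Remark (numbering): C1–C10 are the ring carbons (C1=C10 the E alkene, C2 the acetoxy carbon, C4 the tertiary carbinol, C6 the methacryloyloxy carbon, C7/C8 the ring-fusion carbons), C11 the lactone α-carbon, C12 the lactone carbonyl, C13 the hydroxymethyl carbon; NAP = 2-naphthylmethyl.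
Assumption: 10 is drawn as the expected all-equatorial chair product; its C6 and C1 configurations are erased later (step 8 and step 13).

Step 1
Reactants: 1 3-methylbut-2-enal; 2 allyltributylstannane
Product: 3 (S)-6-methylhepta-1,5-dien-4-ol
Conditions: (S)-BINOL (20 mol %), Ti(OiPr)4 (10 mol %), 4 Å MS, CH2Cl2, −20 °C; then aq. NaHCO3
Reagents that add atoms: none
Why: Keck asymmetric allylation, in which the chiral BINOL–titanium Lewis acid should direct the allylstannane to one carbonyl face and set C2 as (S), (S)-BINOL being the antipode expected to give the (S)-carbinol when the aldehyde substituent outranks allyl.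

Step 2
Reactants: 3 (S)-6-methylhepta-1,5-dien-4-ol
Product: 4 2-({[(4S)-6-methylhepta-1,5-dien-4-yl]oxy}methyl)naphthalene
Conditions: NaH, 2-(bromomethyl)naphthalene, Bu4NI (cat.), THF/DMF, 0 → 25 °C
Reagents that add atoms: 2-(bromomethyl)naphthalene, BrCc1ccc2ccccc2c1
Why: Williamson etherification should install an ether on the C2 oxygen that can chelate in step 4, tolerates base and acid, and is removed oxidatively in step 16.

Step 3
Reactants: 4 2-({[(4S)-6-methylhepta-1,5-dien-4-yl]oxy}methyl)naphthalene
Product: 5 (S)-6-methyl-4-(naphthalen-2-ylmethoxy)hept-5-en-2-one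
Conditions: PdCl2 (10 mol %), CuCl, O2 (1 atm), DMF/H2O 7:1, 25 °C
Reagents that add atoms: water, O
Why: Tsuji–Wacker oxidation (Markovnikov hydroxypalladation by divalent palladium) is selective for the monosubstituted terminal alkene, so the trisubstituted alkene should stay untouched and the C4 methyl ketone should result.

Step 4
Reactants: 5 (S)-6-methyl-4-(naphthalen-2-ylmethoxy)hept-5-en-2-one; 6 1-(tert-butyldimethylsilyloxy)-1-methoxyethene
Product: 7 methyl (3S,5S)-3-hydroxy-3,7-dimethyl-5-(naphthalen-2-ylmethoxy)oct-6-enoate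
Conditions: TiCl4, CH2Cl2, −78 °C; then 6, −78 °C; aq. NaHCO3
Reagents that add atoms: none
Why: Chelation-controlled Mukaiyama aldol addition, in which TiCl4 should bridge the ketone and the C2 ether oxygen in a six-membered chelate so that the ketene silyl acetal attacks the face away from the C2 substituent and sets the C4 tertiary carbinol with C4–OH anti to C2–O.

Step 5
Reactants: 7 methyl (3S,5S)-3-hydroxy-3,7-dimethyl-5-(naphthalen-2-ylmethoxy)oct-6-enoate
Product: 8 methyl (3S,5S)-3-[(tert-butyldimethylsilyl)oxy]-3,7-dimethyl-5-(naphthalen-2-ylmethoxy)oct-6-enoate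
Conditions: TBSOTf, 2,6-lutidine, CH2Cl2, 0 °C
Reagents that add atoms: tert-butyldimethylsilyl trifluoromethanesulfonate, CC(C)(C)[Si](C)(C)OS(=O)(=O)C(F)(F)F
Why: Silylation of the hindered tertiary alcohol with the silyl triflate should prevent retro-aldol cleavage now and β-hydroxy ketone dehydration later.

Step 6
Reactants: 8 methyl (3S,5S)-3-[(tert-butyldimethylsilyl)oxy]-3,7-dimethyl-5-(naphthalen-2-ylmethoxy)oct-6-enoate
Product: 9 (3S,5S)-3-[(tert-butyldimethylsilyl)oxy]-3,7-dimethyl-5-(naphthalen-2-ylmethoxy)oct-6-enal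
Conditions: iBu2AlH, CH2Cl2, −78 °C; Rochelle salt
Reagents that add atoms: none
Why: Partial ester reduction, in which the aluminium hemiacetal should persist at −78 °C and release the aldehyde only on work-up.

Step 7
Reactants: 9 (3S,5S)-3-[(tert-butyldimethylsilyl)oxy]-3,7-dimethyl-5-(naphthalen-2-ylmethoxy)oct-6-enal
Product: 10 (1R,2S,3S,5R)-5-[(tert-butyldimethylsilyl)oxy]-5-methyl-3-(naphthalen-2-ylmethoxy)-2-(prop-1-en-2-yl)cyclohexan-1-ol
Conditions: Me2AlCl, CH2Cl2, −78 → −20 °C
Reagents that add atoms: none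
Why: Lewis-acid-promoted intramolecular carbonyl-ene reaction (isopulegol-type closure), in which C1 of the trisubstituted alkene should attack the aldehyde complex through a chair with the C2 ether, the C4 methyl and the forming isopropenyl group equatorial, making the C6–C1 bond and the isopropenyl group (C9 becomes the terminal CH2) with C1 and C6 trans to their neighbours.

Step 8
Reactants: 10 (1R,2S,3S,5R)-5-[(tert-butyldimethylsilyl)oxy]-5-methyl-3-(naphthalen-2-ylmethoxy)-2-(prop-1-en-2-yl)cyclohexan-1-ol
Product: 11 (2R,3S,5S)-5-[(tert-butyldimethylsilyl)oxy]-5-methyl-3-(naphthalen-2-ylmethoxy)-2-(prop-1-en-2-yl)cyclohexan-1-one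
Conditions: Dess–Martin periodinane, NaHCO3, CH2Cl2, 0 → 25 °C
Reagents that add atoms: none
Why: Dess–Martin oxidation under buffered, non-basic conditions should give the ketone without moving the isopropenyl double bond into conjugation or eliminating the β-oxygen groups.

Step 9
Reactants: 11 (2R,3S,5S)-5-[(tert-butyldimethylsilyl)oxy]-5-methyl-3-(naphthalen-2-ylmethoxy)-2-(prop-1-en-2-yl)cyclohexan-1-one; 12 ethoxyethyne
Product: 13 (1S,2R,3S,5S)-5-[(tert-butyldimethylsilyl)oxy]-1-(ethoxyethynyl)-5-methyl-3-(naphthalen-2-ylmethoxy)-2-(prop-1-en-2-yl)cyclohexan-1-ol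
Conditions: 12, n-BuLi, THF, −78 °C; CeCl3, −78 °C; then 11, −78 °C
Reagents that add atoms: none
Why: 1,2-Addition of the cerium-modified lithium acetylide (weakly basic, so C1 should not be enolised), in which the axial C4 silyloxy group blocks axial attack so that the alkynyl group should enter equatorially at C6, trans to the equatorial isopropenyl group.

Step 10
Reactants: 14 tert-butyl acrylate
Product: 15 tert-butyl 2,3-dihydroxypropanoate (racemic)
Conditions: OsO4 (2 mol %), N-methylmorpholine N-oxide, acetone/H2O, 25 °C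
Reagents that add atoms: N-methylmorpholine N-oxide, C[N+]1([O-])CCOCC1; water, O
Why: Upjohn dihydroxylation of the acrylate should give the racemic diol, whose stereocentre is removed in step 12.

Step 11
Reactants: 15 tert-butyl 2,3-dihydroxypropanoate (racemic)
Product: 16 tert-butyl 3-[(tert-butyldiphenylsilyl)oxy]-2-hydroxypropanoate (racemic)
Conditions: TBDPSCl, imidazole, CH2Cl2, 0 °C
Reagents that add atoms: tert-butyl(chloro)diphenylsilane, CC(C)(C)[Si](Cl)(c1ccccc1)c1ccccc1
Why: Selective silylation of the primary hydroxyl by the bulky silyl chloride.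

Step 12
Reactants: 16 tert-butyl 3-[(tert-butyldiphenylsilyl)oxy]-2-hydroxypropanoate (racemic)
Product: 17 tert-butyl 3-[(tert-butyldiphenylsilyl)oxy]-2-oxopropanoate
Conditions: Dess–Martin periodinane, CH2Cl2, 25 °C
Reagents that add atoms: none
Why: Dess–Martin oxidation of the α-hydroxy ester should give the α-keto ester, which is used directly.

Step 13
Reactants: 13 (1S,2R,3S,5S)-5-[(tert-butyldimethylsilyl)oxy]-1-(ethoxyethynyl)-5-methyl-3-(naphthalen-2-ylmethoxy)-2-(prop-1-en-2-yl)cyclohexan-1-ol; 17 tert-butyl 3-[(tert-butyldiphenylsilyl)oxy]-2-oxopropanoate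
Product: 20 ten-membered keto-butenolide, via potassium allenolate 18 (not isolated), via zinc aldolate 19 (not isolated)
Conditions: KH, 18-crown-6, THF, 0 → 25 °C; ZnCl2, −78 °C; 17, −78 °C; then CF3CO2H, CH2Cl2, 0 → 25 °C (one flask)
Reagents that add atoms: none
Why: Proposed new method: the potassium alkoxide of 13 should undergo an anionic oxy-Cope [3,3] shift through the ethoxyalkyne (C6–C1 broken, C8–C9 made; closest known type is the acetylenic anionic oxy-Cope ring expansion of 1-alkynyl-2-alkenylcycloalkanols), giving ring allenolate 18 in which C7 is the nucleophilic carbon and C8 carries the ethoxy leaving group. Zinc-mediated aldol addition of C7 to the ketone of 17 should make the C7–C11 bond (closest known type is the ketone enolate–pyruvate aldol used for fused butenolides), and trifluoroacetic acid should then cleave the tert-butyl ester, add the carboxyl oxygen to the protonated vinylogous ester at C8 (O–C8 bond), expel ethanol and dehydrate C11, which gives the C7=C11 and C8=C9 double bonds. The ten-membered ring closes by four-atom ring expansion of the cyclohexane through a chair-like sigmatropic array, and the butenolide by 5-exo-trig attack of the carboxyl oxygen on the C8 oxocarbenium ion. No lasting stereocentre is created (C11 is transient and becomes sp2) and C2 and C4 are untouched. The step needs E geometry at C1=C10, which the trans-diequatorial alkynyl/isopropenyl arrangement of 13 should secure; attack at C7, which generating the allenolate with KH in the absence of any proton source should secure; and lactonisation at C8 and not C6, which the ethoxy leaving group on C8 and the extended C8=C9–C10=C1 conjugation should secure, the C8=C9 bond being possible only as the ring-cis isomer next to the E alkene.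

Step 14
Reactants: 20 ten-membered keto-butenolide
Product: 21 (6R)-alcohol
Conditions: (S)-2-methyl-CBS-oxazaborolidine (20 mol %), catecholborane, toluene/CH2Cl2, −78 °C
Reagents that add atoms: none
Why: Corey–Bakshi–Shibata reduction, in which the sp2 carbon C7 acts as the large and the C5 methylene as the small ketone substituent so that the (S)-oxazaborolidine should deliver hydride to the face giving the (6R)-alcohol, with catecholborane reducing 1,2 and leaving the lactone alone.

Step 15
Reactants: 21 (6R)-alcohol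
Product: 22 C6 methacrylate
Conditions: methacrylic anhydride, Et3N, DMAP (cat.), CH2Cl2, 0 → 25 °C
Reagents that add atoms: methacrylic anhydride, C=C(C)C(=O)OC(=O)C(C)=C
Why: DMAP-catalysed acylation of the secondary C6 alcohol, the only free hydroxyl present.

Step 16
Reactants: 22 C6 methacrylate
Product: 23 C2 alcohol
Conditions: DDQ, CH2Cl2/pH 7 buffer, 0 °C
Reagents that add atoms: none
Why: Oxidative cleavage of the 2-naphthylmethyl ether by DDQ (hydride abstraction, then hydrolysis of the hemiacetal) should free the C2 alcohol while the silyl ethers and esters stay.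

Step 17
Reactants: 23 C2 alcohol
Product: 24 C2 acetate
Conditions: Ac2O, pyridine, DMAP (cat.), CH2Cl2, 0 °C
Reagents that add atoms: acetic anhydride, CC(=O)OC(C)=O
Why: DMAP-catalysed acetylation of the only free hydroxyl (secondary, allylic C2).

Step 18
Reactants: 24 C2 acetate
Product: 25 CNP0246543.2
Conditions: HF·pyridine, pyridine, THF, 0 → 40 °C
Reagents that add atoms: none
Why: Fluoride-mediated desilylation under buffered, mildly acidic conditions should remove the primary tert-butyldiphenylsilyl and the tertiary tert-butyldimethylsilyl ether without acyl migration or attack on the methacrylate.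

**Compound list**

1 | 3-methylbut-2-enal (prenal) | CC(C)=CC=O | starting material
2 | allyltributylstannane | C=CC[Sn](CCCC)(CCCC)CCCC | starting material
3 | (S)-6-methylhepta-1,5-dien-4-ol | C=CC[C@H](O)C=C(C)C | intermediate
4 | 2-({[(4S)-6-methylhepta-1,5-dien-4-yl]oxy}methyl)naphthalene | C=CC[C@H](OCc1ccc2ccccc2c1)C=C(C)C | intermediate
5 | (S)-6-methyl-4-(naphthalen-2-ylmethoxy)hept-5-en-2-one | CC(=O)C[C@H](OCc1ccc2ccccc2c1)C=C(C)C | intermediate
6 | 1-(tert-butyldimethylsilyloxy)-1-methoxyethene | C=C(OC)O[Si](C)(C)C(C)(C)C | starting material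
7 | methyl (3S,5S)-3-hydroxy-3,7-dimethyl-5-(naphthalen-2-ylmethoxy)oct-6-enoate | COC(=O)C[C@@](C)(O)C[C@H](OCc1ccc2ccccc2c1)C=C(C)C | intermediate
8 | methyl (3S,5S)-3-[(tert-butyldimethylsilyl)oxy]-3,7-dimethyl-5-(naphthalen-2-ylmethoxy)oct-6-enoate | COC(=O)C[C@@](C)(O[Si](C)(C)C(C)(C)C)C[C@H](OCc1ccc2ccccc2c1)C=C(C)C | intermediate
9 | (3S,5S)-3-[(tert-butyldimethylsilyl)oxy]-3,7-dimethyl-5-(naphthalen-2-ylmethoxy)oct-6-enal | O=CC[C@@](C)(O[Si](C)(C)C(C)(C)C)C[C@H](OCc1ccc2ccccc2c1)C=C(C)C | intermediate
10 | (1R,2S,3S,5R)-5-[(tert-butyldimethylsilyl)oxy]-5-methyl-3-(naphthalen-2-ylmethoxy)-2-(prop-1-en-2-yl)cyclohexan-1-ol (isopropenyl trans to both flanking oxygens; C4 silyloxy axial) | O[C@@H]1C[C@@](C)(O[Si](C)(C)C(C)(C)C)C[C@H](OCc2ccc3ccccc3c2)[C@H]1C(C)=C | intermediate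
11 | (2R,3S,5S)-5-[(tert-butyldimethylsilyl)oxy]-5-methyl-3-(naphthalen-2-ylmethoxy)-2-(prop-1-en-2-yl)cyclohexan-1-one | O=C1C[C@@](C)(O[Si](C)(C)C(C)(C)C)C[C@H](OCc2ccc3ccccc3c2)[C@H]1C(C)=C | intermediate
12 | ethoxyethyne | CCOC#C | starting material
13 | (1S,2R,3S,5S)-5-[(tert-butyldimethylsilyl)oxy]-1-(ethoxyethynyl)-5-methyl-3-(naphthalen-2-ylmethoxy)-2-(prop-1-en-2-yl)cyclohexan-1-ol (alkynyl equatorial, trans to isopropenyl) | CCOC#C[C@]1(O)C[C@@](C)(O[Si](C)(C)C(C)(C)C)C[C@H](OCc2ccc3ccccc3c2)[C@H]1C(C)=C | intermediate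
14 | tert-butyl acrylate | C=CC(=O)OC(C)(C)C | starting material
15 | tert-butyl 2,3-dihydroxypropanoate (racemic) | OCC(O)C(=O)OC(C)(C)C | intermediate
16 | tert-butyl 3-[(tert-butyldiphenylsilyl)oxy]-2-hydroxypropanoate (racemic) | CC(C)(C)OC(=O)C(O)CO[Si](c1ccccc1)(c1ccccc1)C(C)(C)C | intermediate
17 | tert-butyl 3-[(tert-butyldiphenylsilyl)oxy]-2-oxopropanoate | CC(C)(C)OC(=O)C(=O)CO[Si](c1ccccc1)(c1ccccc1)C(C)(C)C | intermediate
18 | potassium allenolate of the ring-expanded ten-membered ketone (C6–O−, C6=C7=C8, 8-ethoxy, 1(10)E; C2 and C4 as in the target) | [K+].[O-]C1C[C@@](C)(O[Si](C)(C)C(C)(C)C)C[C@H](OCc2ccc3ccccc3c2)/C=C(C)/CC(OCC)=C=1 | intermediate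
19 | zinc aldolate at C7 (drawn as the free tertiary alcohol; C6 ketone, C7=C8 enol ether with 8-ethoxy, C11 carbinol as an epimer mixture, tert-butyl ester) | O=C1C[C@@](C)(O[Si](C)(C)C(C)(C)C)C[C@H](OCc2ccc3ccccc3c2)/C=C(C)/C/C(OCC)=C1/C(O)(CO[Si](c4ccccc4)(c4ccccc4)C(C)(C)C)C(=O)OC(C)(C)C | intermediate
20 | ten-membered keto-butenolide: 6-oxo, 2-O-NAP, 4-O-TBS, 13-O-TBDPS form of the target skeleton (1(10)E; C8=C9 ring-cis with the lactone oxygen trans to C10; C2 and C4 as in the target) | O=C1C[C@@](C)(O[Si](C)(C)C(C)(C)C)C[C@H](OCc3ccc4ccccc4c3)/C=C(C)/C=C2/OC(=O)C(CO[Si](c5ccccc5)(c5ccccc5)C(C)(C)C)=C12 | intermediate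
21 | (6R)-alcohol: 6-hydroxy, 2-O-NAP, 4-O-TBS, 13-O-TBDPS | O[C@@H]1C[C@@](C)(O[Si](C)(C)C(C)(C)C)C[C@H](OCc3ccc4ccccc4c3)/C=C(C)/C=C2/OC(=O)C(CO[Si](c5ccccc5)(c5ccccc5)C(C)(C)C)=C21 | intermediate
22 | C6 methacrylate: 6-O-methacryloyl, 2-O-NAP, 4-O-TBS, 13-O-TBDPS | C=C(C)C(=O)O[C@@H]1C[C@@](C)(O[Si](C)(C)C(C)(C)C)C[C@H](OCc3ccc4ccccc4c3)/C=C(C)/C=C2/OC(=O)C(CO[Si](c5ccccc5)(c5ccccc5)C(C)(C)C)=C21 | intermediate
23 | C2 alcohol: 6-O-methacryloyl, 2-hydroxy, 4-O-TBS, 13-O-TBDPS | C=C(C)C(=O)O[C@@H]1C[C@@](C)(O[Si](C)(C)C(C)(C)C)C[C@H](O)/C=C(C)/C=C2/OC(=O)C(CO[Si](c3ccccc3)(c3ccccc3)C(C)(C)C)=C21 | intermediate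
24 | C2 acetate: 6-O-methacryloyl, 2-O-acetyl, 4-O-TBS, 13-O-TBDPS | C=C(C)C(=O)O[C@@H]1C[C@@](C)(O[Si](C)(C)C(C)(C)C)C[C@H](OC(C)=O)/C=C(C)/C=C2/OC(=O)C(CO[Si](c3ccccc3)(c3ccccc3)C(C)(C)C)=C21 | intermediate
25 | CNP0246543.2 | C=C(C)C(=O)O[C@@H]1C[C@@](C)(O)C[C@H](OC(C)=O)/C=C(C)/C=C2/OC(=O)C(CO)=C21 | target

**Step count and risks**

Total steps: 18. Longest linear sequence: 15 steps (steps 1–9 and 13–18); steps 10–12 are a three-step side branch.

Steps most likely to fail:

1. Step 13 (proposed new method). What may go wrong: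
   - fragmentation of the propargylic alkoxide back to ketone and acetylide in place of the sigmatropic shift;
   - proton transfer from the enolisable keto ester to the allenolate in place of carbonyl addition;
   - lactonisation toward C6, or ionisation of the allylic C2 ether in the acid stage.

   The fallback uses known reaction types only, sets out from ketone 11 and returns at 20. Ethynylmagnesium bromide (HC≡CMgBr, CeCl3, THF, −78 °C) would give ethynyl carbinol F1. KH/18-crown-6 would effect the known acetylenic anionic oxy-Cope ring expansion, and protonation would give cyclodecadienone F2. Wacker-type oxidation of the enone (Na2PdCl4 cat., tert-butyl hydroperoxide, AcOH/H2O, 50 °C) would give ring 1,3-dione F3. Knoevenagel condensation of F3 with keto ester 17 (TiCl4, pyridine, THF, 0 °C) would give alkylidene dione F4. CF3CO2H would then cleave the tert-butyl ester and cyclodehydrate the resulting 4-oxo-2-enoic acid (lactol formation at C8, dehydration toward C9 into conjugation with C1=C10) to 20.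

2. Step 7. What may go wrong: ionisation of the allylic naphthylmethyl ether or β-elimination of the silyloxy group under the Lewis acid, outrunning attack of the oxygen-deactivated alkene on the aldehyde.

   The fallback sets out from ester 8 and returns at 10. Ene-type allylic chlorination with double-bond shift (N-chlorosuccinimide, PhSeCl cat., CH2Cl2) would give allylic chloride F5. Reduction with iBu2AlH at −78 °C would give chloro aldehyde F6. CrCl2 in THF would then close the ring by intramolecular Nozaki–Hiyama allylation: the allylchromium species formed by divalent chromium attacks the aldehyde through its γ-carbon C1, under neutral conditions, to give 10 with the isopropenyl group and the anti hydroxyl.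

3. Step 14. What may go wrong: conjugate (1,4) hydride delivery to the ene-dione-like C6(=O)–C7=C11–C12(=O) system, or a mismatch between catalyst control and the facial bias of the ten-membered ring, leading to poor facial selectivity at C6.

   The fallback sets out from 20 and returns at 22. Luche reduction (NaBH4, CeCl3·7H2O, MeOH, −78 °C) would give 21 together with C6 epimer alcohol F7. After separation, 21 is acylated as in step 15. F7 is converted into the same ester 22 by Mitsunobu esterification with methacrylic acid (PPh3, DIAD, THF, 0 °C), which installs the methacrylate with inversion at C6, so both epimers converge.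

Further compounds
F1 | step 13 | ethynyl carbinol: 1-ethynyl analogue of 13 | C#C[C@]1(O)C[C@@](C)(O[Si](C)(C)C(C)(C)C)C[C@H](OCc2ccc3ccccc3c2)[C@H]1C(C)=C
F2 | step 13 | cyclodecadienone: ten-membered 6-oxo-7,1(10)-diene (C7=C8 ring-cis, 1(10)E), 2-O-NAP, 4-O-TBS | O=C1/C=C\C/C(C)=C/[C@@H](OCc2ccc3ccccc3c2)C[C@](C)(O[Si](C)(C)C(C)(C)C)C1
F3 | step 13 | ring 1,3-dione: ten-membered 6,8-dioxo-1(10)E-ene, 2-O-NAP, 4-O-TBS | O=C1CC(=O)C/C(C)=C/[C@@H](OCc2ccc3ccccc3c2)C[C@](C)(O[Si](C)(C)C(C)(C)C)C1
F4 | step 13 | alkylidene dione: Knoevenagel adduct of F3 at C7 with 17 (C7=C11, tert-butyl ester, 13-O-TBDPS; alkene isomers interconvert) | O=C1C(=C(CO[Si](c2ccccc2)(c2ccccc2)C(C)(C)C)C(=O)OC(C)(C)C)C(=O)C/C(C)=C/[C@@H](OCc2ccc3ccccc3c2)C[C@](C)(O[Si](C)(C)C(C)(C)C)C1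
F5 | step 7 | allylic chloride: methyl (3S,5S)-3-[(tert-butyldimethylsilyl)oxy]-6-chloro-3,7-dimethyl-5-(naphthalen-2-ylmethoxy)oct-7-enoate (C6 epimers) | COC(=O)C[C@@](C)(O[Si](C)(C)C(C)(C)C)C[C@H](OCc1ccc2ccccc2c1)C(Cl)C(C)=C
F6 | step 7 | chloro aldehyde: (3S,5S)-3-[(tert-butyldimethylsilyl)oxy]-6-chloro-3,7-dimethyl-5-(naphthalen-2-ylmethoxy)oct-7-enal (C6 epimers) | O=CC[C@@](C)(O[Si](C)(C)C(C)(C)C)C[C@H](OCc1ccc2ccccc2c1)C(Cl)C(C)=C
F7 | step 14 | C6 epimer alcohol: (6S)-epimer of 21 | O[C@H]1C[C@@](C)(O[Si](C)(C)C(C)(C)C)C[C@H](OCc3ccc4ccccc4c3)/C=C(C)/C=C2/OC(=O)C(CO[Si](c5ccccc5)(c5ccccc5)C(C)(C)C)=C21
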